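**Retrosynthetic overview**
1. The ester C–O bond is cut first: the diterpenoid acid opens (R)-PMB glycidyl ether as its carboxylate; acetylation and PMB removal then give the 1-acyl-2-acetyl-sn-glycerol.
2. The 4-methylpent-3-enyl chain on C5=C6 comes from a Johnson–Claisen rearrangement of a 5-methylidene-6-ol followed by a Wittig reaction; the methylidene ketone comes from a Mannich reaction on the enolate left when Me2CuLi installs the 4a-methyl (cis) on an octalenone.
3. The ring A stereocentres (C1, C2) are set earlier, on the rigid (S)-Wieland–Miescher ketone with its enone masked as a dithiolane (C2 methylation, C1 methylenation/hydroboration).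
4. The Wieland–Miescher ketone comes from a proline aldol condensation of the triketone made by the key intermolecular Michael addition of 2-methylcyclohexane-1,3-dione to methyl vinyl ketone (C8–C8a bond).
5. Ring order: ring A is the dione ring from the start; ring B is closed by the Michael/aldol annulation.

Assumption: all bicyclic compounds are numbered like the target acid (C1 bears the carboxyl carbon, C2 the secondary methyl, C4a and C8a the angular methyls, C5 the side chain); "down" is the face of the 8a-methyl, "up" the other face.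

**Step 1**
Reactants: 1 2-methylcyclohexane-1,3-dione; 2 but-3-en-2-one (methyl vinyl ketone)
Product: 3 2-methyl-2-(3-oxobutyl)cyclohexane-1,3-dione
Conditions: H2O, AcOH (cat.), hydroquinone (cat.), 75 °C
Reagents that add atoms: none
Why: Michael addition of the dione enol to the enone joins the two fragments through the future C8–C8a bond; the new quaternary carbon is still prochiral.

**Step 2**
Reactants: 3 triketone
Product: 5 (S)-8a-methyl-3,4,8,8a-tetrahydronaphthalene-1,6(2H,7H)-dione [(S)-Wieland–Miescher ketone], via cis-ketol 4 (not isolated)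
Conditions: L-proline (5 mol %), DMSO, 35 °C, 4 d; recrystallization (Et2O/hexane) to >99% ee
Reagents that add atoms: none
Why: Hajos–Parrish–Eder–Sauer–Wiechert aldol condensation, in which the proline enamine of the side-chain ketone attacks one of the two enantiotopic ring carbonyls through a hydrogen-bonded chair transition state and so fixes C8a as S.

**Step 3**
Reactants: 5 (S)-Wieland–Miescher ketone
Product: 6 6-(1,3-dithiolane) of 5 (C1 ketone free; C4a=C5 kept)
Conditions: HSCH2CH2SH (1.05 equiv), p-toluenesulfonic acid (cat.), AcOH, rt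
Reagents that add atoms: ethane-1,2-dithiol (SCCS)
Why: Chemoselective thioketalization, since in acetic acid the conjugated carbonyl reacts with the dithiol much faster than the neopentyl saturated ketone and the double bond does not migrate.

**Step 4**
Reactants: 6 dithiolane ketone
Product: 7 2-methyl ketone (2-Me up and equatorial; 8a-Me down and axial; 6-dithiolane)
Conditions: LiN(iPr)2, THF, −78 °C; MeI, −78 → 0 °C; then NaOMe (cat.), MeOH, rt
Reagents that add atoms: iodomethane (CI)
Why: Enolate alkylation at C2, the only enolizable position, followed by base equilibration that puts the methyl equatorial and trans to the axial 8a-methyl on the conformationally locked ring A (no 1,3-diaxial Me/Me).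

**Step 5**
Reactants: 7 2-methyl ketone
Product: 8 1-methylidene compound (C1=CH2; 2-Me up; 8a-Me down; 6-dithiolane)
Conditions: Ph3PCH3Br, KOtBu, toluene, 90 °C
Reagents that add atoms: methyltriphenylphosphonium bromide (C[P+](c1ccccc1)(c1ccccc1)c1ccccc1.[Br-])
Why: Wittig methylenation under forcing conditions suited to hindered ketones; any C2 epimerization before olefination only returns the equatorial methyl.

**Step 6**
Reactants: 8 1-methylidene compound
Product: 10 primary alcohol (1-CH2OH down and equatorial; 2-Me up; 8a-Me down; 6-dithiolane), via alkyl-9-BBN adduct 9 (not isolated)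
Conditions: 9-borabicyclo[3.3.1]nonane (9-BBN), THF, 65 °C; then Me3NO·2H2O, 65 °C
Reagents that add atoms: trimethylamine N-oxide (C[N+](C)(C)[O-])
Why: Anti-Markovnikov hydroboration–oxidation in which the bulky borane reacts only at the terminal alkene and delivers H to C1 from the top face, anti to the adjacent axial 8a-methyl, so the CH2OH ends equatorial and trans to the 2-methyl; the amine oxide leaves sulfur untouched.

**Step 7**
Reactants: 10 primary alcohol
Product: 11 TBS ether of 10
Conditions: TBSCl, imidazole, DMF, rt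
Reagents that add atoms: tert-butyldimethylsilyl chloride (CC(C)(C)[Si](C)(C)Cl)
Why: Standard silylation of an unhindered primary hydroxyl; no stereocentre is touched.

**Step 8**
Reactants: 11 TBS ether dithiolane
Product: 12 enone (6-oxo; C4a=C5; 1-CH2OTBS down; 2-Me up; 8a-Me down)
Conditions: MeI (excess), CaCO3, MeCN/H2O (4:1), 55 °C
Reagents that add atoms: water (O)
Why: S-alkylative hydrolysis of the allylic dithiolane (sulfonium formation, then water) regenerates the conjugated enone under neutral conditions that spare the silyl ether.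

**Step 9**
Reactants: 12 enone
Product: 14 trimethylsilyl enol ether (C5=C6–OSiMe3; 4a-Me down, cis to 8a-Me), via lithium enolate 13 (not isolated)
Conditions: CuI, MeLi (2 equiv per Cu), Et2O, 0 °C; then TMSCl, 12, THF, −78 → 0 °C; Et3N quench
Reagents that add atoms: lithium dimethylcuprate Me2CuLi ([Li+].C[Cu-]C); chlorotrimethylsilane (C[Si](C)(C)Cl)
Why: Silyl-accelerated cuprate 1,4-addition, which on 8a-methyl octalenones puts the methyl on C4a cis to the angular methyl (the cis path avoids the four syn-axial contacts of the trans-decalin path) and traps the enolate regiospecifically at C5=C6.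

**Step 10**
Reactants: 14 trimethylsilyl enol ether
Product: 15 Mannich base (5-CH2NMe2; 6-oxo; C5 epimers)
Conditions: CH2=NMe2+ I− (1.5 equiv), CH2Cl2, rt; aq. NaHCO3 work-up
Reagents that add atoms: N,N-dimethylmethyleneiminium iodide (C=[N+](C)C.[I-])
Why: Mannich reaction of a regiodefined silyl enol ether with a preformed, small iminium ion gives C–C bond formation only at C5; the C5 configuration is removed in the next step.

**Step 11**
Reactants: 15 Mannich base
Product: 17 exocyclic enone (5-methylidene-6-oxo), via ammonium iodide 16 (not isolated)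
Conditions: MeI, Et2O, rt; then NaHCO3, CH2Cl2/H2O, rt
Reagents that add atoms: none
Why: N-Quaternization followed by E1cB (Hofmann-type) elimination of trimethylamine gives the α-methylene ketone, which is used at once.

**Step 12**
Reactants: 17 exocyclic enone
Product: 18 allylic alcohol (5-methylidene-6-ol; C6 epimers)
Conditions: NaBH4, CeCl3·7H2O, MeOH, −20 °C
Reagents that add atoms: none
Why: Luche 1,2-reduction of the enone; the C6 carbinol configuration is irrelevant because C6 becomes sp2 in the next step.

**Step 13**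
Reactants: 18 allylic alcohol
Product: 21 ethyl 3-(decalin-5-en-5-yl)propanoate (C5=C6; 1-CH2OTBS; 2,4a,8a-trimethyl), via mixed orthoester 19 (not isolated), via ketene acetal 20 (not isolated)
Conditions: CH3C(OEt)3 (excess), EtCO2H (cat.), 140 °C, EtOH distilled off
Reagents that add atoms: triethyl orthoacetate (CC(OCC)(OCC)OCC)
Why: Johnson–Claisen [3,3]-sigmatropic rearrangement moves the double bond into the ring at C5=C6 and adds a two-carbon ester at the former exocyclic CH2; no stereocentre is formed.

**Step 14**
Reactants: 21 ethyl ester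
Product: 22 3-(decalin-5-en-5-yl)propan-1-ol
Conditions: LiAlH4, THF, 0 °C
Reagents that add atoms: none
Why: Hydride reduction of the only carbonyl group; the silyl ether and the alkene are inert.

**Step 15**
Reactants: 22 primary alcohol
Product: 23 3-(decalin-5-en-5-yl)propanal
Conditions: Dess–Martin periodinane, NaHCO3, CH2Cl2, rt
Reagents that add atoms: none
Why: Dess–Martin oxidation stops cleanly at the aldehyde under buffered, non-acidic conditions.

**Step 16**
Reactants: 23 aldehyde
Product: 24 TBS ether carrying the 4-methylpent-3-enyl chain on C5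
Conditions: iPrPPh3I, n-BuLi, THF, 0 °C; then 23, −78 °C → rt
Reagents that add atoms: isopropyltriphenylphosphonium iodide (CC(C)[P+](c1ccccc1)(c1ccccc1)c1ccccc1.[I-])
Why: Wittig olefination with the isopropylidene ylide gives the trisubstituted alkene, for which no E/Z question arises.

**Step 17**
Reactants: 24 TBS ether
Product: 25 [(1S,2R,4aR,8aR)-2,4a,8a-trimethyl-5-(4-methylpent-3-en-1-yl)-1,2,3,4,4a,7,8,8a-octahydronaphthalen-1-yl]methanol
Conditions: Bu4NF, THF, rt
Reagents that add atoms: none
Why: Fluoride-induced desilylation; nothing else in the molecule is fluoride- or base-sensitive.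

**Step 18**
Reactants: 25 primary alcohol
Product: 26 (1S,2R,4aR,8aR)-1-carbaldehyde
Conditions: Dess–Martin periodinane, NaHCO3, CH2Cl2, 0 °C → rt
Reagents that add atoms: none
Why: Dess–Martin oxidation under neutral conditions; the formyl group is already in the stable equatorial position of the all-equatorial ring A chair, so C1 cannot drift.

**Step 19**
Reactants: 26 aldehyde
Product: 27 (1S,2R,4aR,8aR)-2,4a,8a-trimethyl-5-(4-methylpent-3-en-1-yl)-1,2,3,4,4a,7,8,8a-octahydronaphthalene-1-carboxylic acid
Conditions: NaClO2, NaH2PO4, 2-methylbut-2-ene (excess), t-BuOH/H2O, rt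
Reagents that add atoms: sodium chlorite NaClO2 ([Na+].[O-]Cl=O)
Why: Pinnick oxidation works on hindered aldehydes, and the alkene scavenger removes HOCl before it can attack the two trisubstituted alkenes.

**Step 20**
Reactants: 28 (S)-oxiran-2-ylmethanol [(S)-glycidol]
Product: 29 (R)-2-{[(4-methoxybenzyl)oxy]methyl}oxirane
Conditions: NaH, 4-methoxybenzyl chloride, Bu4NI (cat.), THF/DMF, 0 °C → rt
Reagents that add atoms: 4-methoxybenzyl chloride (COc1ccc(CCl)cc1)
Why: Williamson etherification at oxygen; the stereocentre is untouched and only its descriptor changes from S to R by priority.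

**Step 21**
Reactants: 27 acid; 29 (R)-PMB glycidyl ether (1.5 equiv)
Product: 30 (S)-2-hydroxy-3-[(4-methoxybenzyl)oxy]propyl ester of 27 (1-O-acyl-3-O-PMB-sn-glycerol)
Conditions: Bu4NBr (10 mol %), toluene, 100 °C
Reagents that add atoms: none
Why: Onium-salt-catalysed SN2 opening of the terminal epoxide by the carboxylate at the CH2 carbon forms the hindered ester through oxygen, not at the crowded acyl carbon, and leaves the glycerol stereocentre untouched.

**Step 22**
Reactants: 30 hydroxy ester
Product: 31 (S)-2-acetoxy-3-[(4-methoxybenzyl)oxy]propyl ester of 27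
Conditions: Ac2O, pyridine, 4-(dimethylamino)pyridine (cat.), CH2Cl2, 0 °C
Reagents that add atoms: acetic anhydride (CC(=O)OC(C)=O)
Why: Nucleophile-catalysed acylation of the only free hydroxyl at low temperature, before the hindered primary ester can migrate.

**Step 23**
Reactants: 31 PMB ether
Product: 32 (S)-2-acetoxy-3-hydroxypropyl (1S,2R,4aR,8aR)-2,4a,8a-trimethyl-5-(4-methylpent-3-en-1-yl)-1,2,3,4,4a,7,8,8a-octahydronaphthalene-1-carboxylate (target)
Conditions: 2,3-dichloro-5,6-dicyano-1,4-benzoquinone (DDQ), CH2Cl2/pH 7 phosphate buffer (10:1), 0 °C; fast chromatography on boric-acid-treated silica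
Reagents that add atoms: none
Why: Oxidative cleavage of the PMB ether under neutral buffered conditions leaves the isolated alkenes alone and avoids the acid- or base-induced 2→3 acetyl migration typical of 1,2-diacylglycerols.

**Compound list**
1 | 2-methylcyclohexane-1,3-dione | CC1C(=O)CCCC1=O | starting material
2 | but-3-en-2-one (methyl vinyl ketone) | CC(=O)C=C | starting material
3 | 2-methyl-2-(3-oxobutyl)cyclohexane-1,3-dione | CC(=O)CCC1(C)C(=O)CCCC1=O | intermediate
4 | (4aS,8aS)-4a-hydroxy-8a-methyloctahydronaphthalene-1,6-dione (cis ketol, not isolated) | O=C1CCC[C@]2(O)CC(=O)CC[C@]12C | intermediate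
5 | (S)-8a-methyl-3,4,8,8a-tetrahydronaphthalene-1,6(2H,7H)-dione | O=C1CCCC2=CC(=O)CC[C@]12C | intermediate
6 | 6-(1,3-dithiolane) of 5, C1 ketone free | O=C1CCCC2=CC3(SCCS3)CC[C@]12C | intermediate
7 | 2-methyl ketone, 2-Me up (equatorial), 8a-Me down | O=C1[C@H](C)CCC2=CC3(SCCS3)CC[C@]12C | intermediate
8 | 1-methylidene compound | C=C1[C@H](C)CCC2=CC3(SCCS3)CC[C@]12C | intermediate
9 | alkyl-9-BBN adduct (C1–CH2–B, not isolated) | C(B3C4CCCC3CCC4)[C@H]1[C@H](C)CCC2=CC5(SCCS5)CC[C@]12C | intermediate
10 | primary alcohol, 1-CH2OH down, 2-Me up, 8a-Me down, 6-dithiolane | OC[C@H]1[C@H](C)CCC2=CC3(SCCS3)CC[C@]12C | intermediate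
11 | TBS ether of 10 | CC(C)(C)[Si](C)(C)OC[C@H]1[C@H](C)CCC2=CC3(SCCS3)CC[C@]12C | intermediate
12 | enone, 6-oxo, C4a=C5, 1-CH2OTBS | CC(C)(C)[Si](C)(C)OC[C@H]1[C@H](C)CCC2=CC(=O)CC[C@]12C | intermediate
13 | lithium enolate, C5=C6–OLi, cis-4a,8a-dimethyl (not isolated) | CC(C)(C)[Si](C)(C)OC[C@H]1[C@H](C)CC[C@]2(C)C=C(O[Li])CC[C@]12C | intermediate
14 | trimethylsilyl enol ether, C5=C6–OSiMe3, cis-4a,8a-dimethyl | CC(C)(C)[Si](C)(C)OC[C@H]1[C@H](C)CC[C@]2(C)C=C(O[Si](C)(C)C)CC[C@]12C | intermediate
15 | Mannich base, 5-(dimethylaminomethyl)-6-oxo, C5 epimers | CC(C)(C)[Si](C)(C)OC[C@H]1[C@H](C)CC[C@]2(C)C(CN(C)C)C(=O)CC[C@]12C | intermediate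
16 | trimethylammonium iodide of 15 (not isolated) | CC(C)(C)[Si](C)(C)OC[C@H]1[C@H](C)CC[C@]2(C)C(C[N+](C)(C)C)C(=O)CC[C@]12C.[I-] | intermediate
17 | 5-methylidene-6-oxo compound | CC(C)(C)[Si](C)(C)OC[C@H]1[C@H](C)CC[C@]2(C)C(=C)C(=O)CC[C@]12C | intermediate
18 | 5-methylidene-6-ol, C6 epimers | CC(C)(C)[Si](C)(C)OC[C@H]1[C@H](C)CC[C@]2(C)C(=C)C(O)CC[C@]12C | intermediate
19 | mixed orthoester at C6–O (not isolated) | CC(C)(C)[Si](C)(C)OC[C@H]1[C@H](C)CC[C@]2(C)C(=C)C(OC(C)(OCC)OCC)CC[C@]12C | intermediate
20 | ketene acetal at C6–O (not isolated) | CC(C)(C)[Si](C)(C)OC[C@H]1[C@H](C)CC[C@]2(C)C(=C)C(OC(=C)OCC)CC[C@]12C | intermediate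
21 | ethyl 3-(decalin-5-en-5-yl)propanoate, 1-CH2OTBS | CC(C)(C)[Si](C)(C)OC[C@H]1[C@H](C)CC[C@]2(C)C(CCC(=O)OCC)=CCC[C@]12C | intermediate
22 | 3-(decalin-5-en-5-yl)propan-1-ol | CC(C)(C)[Si](C)(C)OC[C@H]1[C@H](C)CC[C@]2(C)C(CCCO)=CCC[C@]12C | intermediate
23 | 3-(decalin-5-en-5-yl)propanal | CC(C)(C)[Si](C)(C)OC[C@H]1[C@H](C)CC[C@]2(C)C(CCC=O)=CCC[C@]12C | intermediate
24 | TBS ether with 5-(4-methylpent-3-enyl) chain | CC(C)(C)[Si](C)(C)OC[C@H]1[C@H](C)CC[C@]2(C)C(CCC=C(C)C)=CCC[C@]12C | intermediate
25 | [(1S,2R,4aR,8aR)-2,4a,8a-trimethyl-5-(4-methylpent-3-en-1-yl)-1,2,3,4,4a,7,8,8a-octahydronaphthalen-1-yl]methanol | OC[C@H]1[C@H](C)CC[C@]2(C)C(CCC=C(C)C)=CCC[C@]12C | intermediate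
26 | (1S,2R,4aR,8aR)-1-carbaldehyde | O=C[C@H]1[C@H](C)CC[C@]2(C)C(CCC=C(C)C)=CCC[C@]12C | intermediate
27 | (1S,2R,4aR,8aR)-1-carboxylic acid | OC(=O)[C@H]1[C@H](C)CC[C@]2(C)C(CCC=C(C)C)=CCC[C@]12C | intermediate
28 | (S)-oxiran-2-ylmethanol [(S)-glycidol] | OC[C@H]1CO1 | starting material
29 | (R)-2-{[(4-methoxybenzyl)oxy]methyl}oxirane | COc1ccc(COC[C@H]2CO2)cc1 | intermediate
30 | (S)-2-hydroxy-3-[(4-methoxybenzyl)oxy]propyl ester of 27 | COc1ccc(COC[C@H](O)COC(=O)[C@H]2[C@H](C)CC[C@]3(C)C(CCC=C(C)C)=CCC[C@]23C)cc1 | intermediate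
31 | (S)-2-acetoxy-3-[(4-methoxybenzyl)oxy]propyl ester of 27 | COc1ccc(COC[C@H](OC(C)=O)COC(=O)[C@H]2[C@H](C)CC[C@]3(C)C(CCC=C(C)C)=CCC[C@]23C)cc1 | intermediate
32 | (S)-2-acetoxy-3-hydroxypropyl (1S,2R,4aR,8aR)-2,4a,8a-trimethyl-5-(4-methylpent-3-en-1-yl)-1,2,3,4,4a,7,8,8a-octahydronaphthalene-1-carboxylate | CC(=O)O[C@@H](CO)COC(=O)[C@H]1[C@H](C)CC[C@]2(C)C(CCC=C(C)C)=CCC[C@]12C | target

**Totals**
Total step count: 23. Longest linear sequence: 22 steps (steps 1–19, then 21–23); step 20 is a one-step side branch.

**Three steps most likely to fail, with fallbacks**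

Step 6 (hydroboration of the hindered methylidene compound; risks are attack on the ring alkene and incomplete facial control). The fallback sets out from ketone 7 and returns at alcohol 10, replacing kinetic control by thermodynamic control at C1. Ketone 7 is treated with methoxymethylidenetriphenylphosphorane (from (methoxymethyl)triphenylphosphonium chloride and KOtBu, toluene, 90 °C) to give the methyl enol ether F1 as an E/Z mixture. Hydrolysis with aqueous HCl in THF gives the aldehyde F2, which is stirred with K2CO3 in MeOH so that the formyl group settles in the equatorial, down position on the locked ring A. NaBH4 in MeOH then gives 10.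

Step 9 (cuprate addition that creates the second quaternary centre next to the first). The fallback sets out from enone 12 and returns at silyl enol ether 14, delivering the methyl group intramolecularly as a cyclopropane. Luche reduction of 12 (NaBH4, CeCl3·7H2O, MeOH) gives the allylic alcohol F3 with the 6-hydroxyl down, cis to the 8a-methyl. Hydroxyl-directed Simmons–Smith cyclopropanation (Et2Zn, CH2I2, CH2Cl2, 0 °C) places the CH2 on the same face and gives the 4a,5-methano carbinol F4. Dess–Martin oxidation gives the cyclopropyl ketone F5. Li in liquid NH3/THF at −78 °C cleaves the C5–CH2 bond, the one that overlaps with the carbonyl π system, which leaves the 4a-methyl cis to the 8a-methyl and the lithium enolate 13; this is silylated with TMSCl/Et3N to 14.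

Step 21 (epoxide opening by the hindered acid; risks are slow reaction and partial 1→2 acyl shift at 100 °C). The fallback sets out from acid 27 and epoxide 29 and returns at hydroxy ester 30, using acyl transfer instead of carboxylate alkylation. Epoxide 29 is hydrolysed (KOH, DMSO/H2O, 80 °C) to (R)-3-[(4-methoxybenzyl)oxy]propane-1,2-diol F6. Acid 27 is converted with oxalyl chloride and a drop of DMF in CH2Cl2 into the acid chloride F7. F7 acylates only the primary hydroxyl of F6 (pyridine, 4-(dimethylamino)pyridine, CH2Cl2, 0 °C), because the bulky acyl group discriminates strongly against the secondary hydroxyl, and gives 30.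

**Further compounds**
F1 | step 6 | methyl enol ether, 1-(methoxymethylidene) analogue of 8 (E/Z mixture) | COC=C1[C@H](C)CCC2=CC3(SCCS3)CC[C@]12C
F2 | step 6 | 1-carbaldehyde, CHO down (equatorial), 2-Me up, 6-dithiolane | O=C[C@H]1[C@H](C)CCC2=CC3(SCCS3)CC[C@]12C
F3 | step 9 | allylic alcohol from 12, 6-OH down, C4a=C5 | CC(C)(C)[Si](C)(C)OC[C@H]1[C@H](C)CCC2=C[C@@H](O)CC[C@]12C
F4 | step 9 | 4a,5-methano carbinol, CH2 and 6-OH down | CC(C)(C)[Si](C)(C)OC[C@H]1[C@H](C)CC[C@@]23C[C@H]3[C@@H](O)CC[C@]12C
F5 | step 9 | 4a,5-methano-6-ketone, CH2 down | CC(C)(C)[Si](C)(C)OC[C@H]1[C@H](C)CC[C@@]23C[C@H]3C(=O)CC[C@]12C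
F6 | step 21 | (R)-3-[(4-methoxybenzyl)oxy]propane-1,2-diol | COc1ccc(COC[C@H](O)CO)cc1
F7 | step 21 | acid chloride of 27 | ClC(=O)[C@H]1[C@H](C)CC[C@]2(C)C(CCC=C(C)C)=CCC[C@]12C
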